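**Plan**
1. Retrosynthesis: after removal of three protecting groups, ring A is cut at two neighbouring bonds at once, C6–O (diaryl ether) and C1–CO2H. Because C1 (carboxyl) and C6 (aryloxy) are adjacent and C1 also adjoins the methoxy-bearing C2, both bonds map onto a 3-methoxyaryne of ring A (triple bond C1–C6) that takes the ring B phenoxide at C6 and carbon dioxide at C1.
2. The aryne is stored as a silylaryl triflate (SiMe3 on C1, OTf on C6) made from 4-hydroxy-2-methoxybenzaldehyde: the C3 side chain by Grignard addition, oxidation and asymmetric reduction, the silicon by carbamate-directed lithiation between the two ring oxygens.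
3. Ring B comes from 2-methoxy-4-methylphenol by ortho-formylation, demethylation, selective MOM protection of the outer hydroxyl and acetalisation.
4. Forward order: side chain on ring A, then silicon and triflate, then one three-component coupling joining ring A, ring B and CO2; no ring is formed anywhere; acid and then fluoride unmask the target.
5. Stereochemistry: the single (S)-carbinol centre is set by Corey–Bakshi–Shibata reduction of the aryl isobutyl ketone with the (R)-oxazaborolidine and is carried as its triisopropylsilyl ether to the last step.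

Key step: step 12

Remark: ring A is numbered C1 (CO2H), C2 (OCH3), C3 (side chain), C6 (O-aryl) and ring B C1' (ether O), C2' (OH), C4' (CH3), C6' (CHO); the carbinol carbon of the target is (S). 2-Methoxy-4-methylphenol is taken as the ring B source because its single free ortho position makes the formylation unambiguous.

**Route**

Step 1
Reactants: 1 4-hydroxy-2-methoxybenzaldehyde; 2 isobutylmagnesium bromide
Product: 3 rac-4-(1-hydroxy-3-methylbutyl)-3-methoxyphenol
Conditions: 2 (3.2 equiv), THF, 0 °C → rt; aq. NH4Cl; used crude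
Reagents that add atoms: none
Why: Grignard addition to the aldehyde, in which the first equivalent of 2 only deprotonates the phenol and the magnesium phenoxide still accepts the nucleophile at the formyl carbon, as with vanillin-type aldehydes; the carbinol is racemic because it is oxidised in step 2.

Step 2
Reactants: 3 rac-4-(1-hydroxy-3-methylbutyl)-3-methoxyphenol
Product: 4 1-(4-hydroxy-2-methoxyphenyl)-3-methylbutan-1-one
Conditions: DDQ (1.1 equiv), 1,4-dioxane, rt
Reagents that add atoms: none
Why: DDQ dehydrogenation of a para-hydroxybenzylic alcohol (hydride abstraction assisted by the para oxygen) is selective for this activated carbinol and leaves the phenol free for step 3.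

Step 3
Reactants: 4 1-(4-hydroxy-2-methoxyphenyl)-3-methylbutan-1-one
Product: 5 3-methoxy-4-(3-methylbutanoyl)phenyl N-isopropylcarbamate
Conditions: i-PrNCO, Et3N (cat.), CH2Cl2, rt
Reagents that add atoms: isopropyl isocyanate, CC(C)N=C=O
Why: Base-catalysed addition of the phenol to the isocyanate (carbamoylation) installs the N-isopropyl carbamate that later serves as a removable directing group for ortho-lithiation.

Step 4
Reactants: 5 3-methoxy-4-(3-methylbutanoyl)phenyl N-isopropylcarbamate
Product: 6 4-[(1S)-1-hydroxy-3-methylbutyl]-3-methoxyphenyl N-isopropylcarbamate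
Conditions: (R)-Me-CBS oxazaborolidine [(R)-1-methyl-3,3-diphenyltetrahydro-1H,3H-pyrrolo[1,2-c][1,3,2]oxazaborole] (0.2 equiv), BH3·SMe2, THF, −20 °C; MeOH quench, aq. NH4Cl
Reagents that add atoms: none
Why: Corey–Bakshi–Shibata reduction, in which the aryl group acts as the large and the isobutyl group as the small substituent, so that the (R)-oxazaborolidine–borane complex should deliver hydride to the Re face of the ketone and set the (S)-carbinol.

Step 5
Reactants: 6 4-[(1S)-1-hydroxy-3-methylbutyl]-3-methoxyphenyl N-isopropylcarbamate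
Product: 7 3-methoxy-4-[(1S)-3-methyl-1-(triisopropylsilyloxy)butyl]phenyl N-isopropylcarbamate
Conditions: TIPSOTf, 2,6-lutidine, CH2Cl2, 0 °C → rt; aq. NaHCO3
Reagents that add atoms: triisopropylsilyl trifluoromethanesulfonate, CC(C)[Si](OS(=O)(=O)C(F)(F)F)(C(C)C)C(C)C
Why: O-silylation of the secondary benzylic alcohol with a silyl triflate and a hindered pyridine base breaks no bond at the stereocentre, and the triisopropylsilyl ether is chosen to survive butyllithium and the fluoride of step 12.

Step 6
Reactants: 7 3-methoxy-4-[(1S)-3-methyl-1-(triisopropylsilyloxy)butyl]phenyl N-isopropylcarbamate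
Product: 11 3-methoxy-4-[(1S)-3-methyl-1-(triisopropylsilyloxy)butyl]-2-(trimethylsilyl)phenyl N-isopropylcarbamate, via N-silyl carbamate 8 (not isolated), via aryllithium 9 (not isolated), via N-silyl arylsilane 10 (not isolated)
Conditions: TBSOTf, TMEDA, Et2O, 0 °C → rt; n-BuLi (2.2 equiv), TMEDA, −78 °C; TMSCl, −78 °C → rt; aq. NaHSO4 (0 °C, brief)
Reagents that add atoms: chlorotrimethylsilane, C[Si](C)(C)Cl
Why: Directed ortho-metalation of the carbamate after N-silylation in the flask should lithiate the ring carbon flanked by the methoxy and carbamate oxygens, the only site activated by both groups, and the aryllithium is silylated by TMSCl, the N-silyl group being lost on work-up.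

Step 7
Reactants: 11 3-methoxy-4-[(1S)-3-methyl-1-(triisopropylsilyloxy)butyl]-2-(trimethylsilyl)phenyl N-isopropylcarbamate
Product: 13 3-methoxy-4-[(1S)-3-methyl-1-(triisopropylsilyloxy)butyl]-2-(trimethylsilyl)phenyl trifluoromethanesulfonate, via silylphenol 12 (not isolated)
Conditions: DBU, Et2NH, MeCN, 40 °C; then PhNTf2, rt
Reagents that add atoms: N-phenylbis(trifluoromethanesulfonimide), O=S(=O)(N(c1ccccc1)S(=O)(=O)C(F)(F)F)C(F)(F)F
Why: Amine-induced E1cB cleavage of the N–H carbamate (the isocyanate is trapped by diethylamine as a urea) frees the phenoxide, which is triflated in the same flask, the standard entry to ortho-silylaryl triflate aryne precursors.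

Step 8
Reactants: 14 2-methoxy-4-methylphenol
Product: 16 2-hydroxy-3-methoxy-5-methylbenzaldehyde, via salicyl alcohol 15 (not isolated)
Conditions: MgCl2, Et3N, (CH2O)n, MeCN, reflux; aq. HCl
Reagents that add atoms: formaldehyde (as paraformaldehyde), C=O
Why: Magnesium-mediated ortho-formylation of a phenol (Casnati–Skattebøl), in which the magnesium phenoxide directs formaldehyde to the only free ortho position and the hydroxymethyl intermediate is oxidised in place by a second formaldehyde through Oppenauer-type hydride transfer.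

Step 9
Reactants: 16 2-hydroxy-3-methoxy-5-methylbenzaldehyde
Product: 17 2,3-dihydroxy-5-methylbenzaldehyde
Conditions: BBr3, CH2Cl2, −78 °C → rt; H2O
Reagents that add atoms: none
Why: Lewis-acid cleavage of the aryl methyl ether by BBr3, as in the demethylation of ortho-vanillin to 2,3-dihydroxybenzaldehyde.

Step 10
Reactants: 17 2,3-dihydroxy-5-methylbenzaldehyde
Product: 19 2-hydroxy-3-(methoxymethoxy)-5-methylbenzaldehyde, via disodium dianion 18 (not isolated)
Conditions: NaH (2.2 equiv), DMSO/THF, rt; MOMCl (1.0 equiv), rt; aq. NH4Cl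
Reagents that add atoms: chloromethyl methyl ether, COCCl
Why: Williamson-type alkylation of the dianion, in which the C3 phenoxide, neither conjugated with nor chelated to the formyl group, is the more nucleophilic oxygen, so one equivalent of MOMCl should leave the hydrogen-bonded 2-hydroxyl free.

Step 11
Reactants: 19 2-hydroxy-3-(methoxymethoxy)-5-methylbenzaldehyde
Product: 20 2-(1,3-dioxolan-2-yl)-6-(methoxymethoxy)-4-methylphenol
Conditions: HOCH2CH2OH, HC(OEt)3, PPTS (cat.), CH2Cl2, rt; Et3N quench
Reagents that add atoms: ethane-1,2-diol, OCCO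
Why: Acid-catalysed acetalisation driven by the orthoformate as water scavenger, for which the weak acid PPTS at room temperature should suffice while leaving the aryl MOM ether intact.

Step 12
Reactants: 13 3-methoxy-4-[(1S)-3-methyl-1-(triisopropylsilyloxy)butyl]-2-(trimethylsilyl)phenyl trifluoromethanesulfonate; 20 2-(1,3-dioxolan-2-yl)-6-(methoxymethoxy)-4-methylphenol; 21 carbon dioxide
Product: 25 6-[2-(1,3-dioxolan-2-yl)-6-(methoxymethoxy)-4-methylphenoxy]-2-methoxy-3-[(1S)-3-methyl-1-(triisopropylsilyloxy)butyl]benzoic acid, via potassium phenoxide 22 (not isolated), via aryne 23 (not isolated), via arylpotassium 24 (not isolated)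
Conditions: 20 (1.5 equiv), KH (1.5 equiv), THF, 0 °C; then KF (3 equiv), 18-crown-6, CO2 (1 atm), 13 added slowly, THF, 0 °C → rt; cold dilute HCl to pH 4
Reagents that add atoms: none
Why: Proposed new method: fluoride attack on the trimethylsilyl group of 13 expels triflate and releases aryne 23, whose triple bond is distorted by the inductively withdrawing C2 methoxy group so that the proton-free phenoxide 22 adds at C6, the terminus remote from the methoxy group, leaving the charge at C1 between two oxygen-bearing carbons (arylpotassium 24). This doubly ortho-oxygenated aryl anion is stabilised enough to be carboxylated by dissolved carbon dioxide, which forms the C1–CO2 bond in the same operation. The closest known reaction types are the aryne/amine/carbon dioxide three-component coupling to anthranilic acids, the fluoride-induced O-arylation of phenols by silylaryl triflates, and the aryne–salicylate annulation, in which the same kind of aryl anion is trapped by an acyl group. No ring is closed and no stereocentre is formed; the (S)-silyloxy centre is remote and untouched. The step needs attack at C6 over C1, secured by the C2 methoxy group, and carboxylation over protonation, secured by the absence of any O–H or N–H donor (phenoxide preformed with KH, THF in place of acetonitrile) and by excess carbon dioxide; Kolbe–Schmitt carboxylation of the phenoxide is excluded because both its ortho positions and its para position are substituted.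

Step 13
Reactants: 25 6-[2-(1,3-dioxolan-2-yl)-6-(methoxymethoxy)-4-methylphenoxy]-2-methoxy-3-[(1S)-3-methyl-1-(triisopropylsilyloxy)butyl]benzoic acid
Product: 26 6-(2-formyl-6-hydroxy-4-methylphenoxy)-2-methoxy-3-[(1S)-3-methyl-1-(triisopropylsilyloxy)butyl]benzoic acid
Conditions: 2 M HCl (aq), THF, 40 °C
Reagents that add atoms: water, O
Why: Acid-catalysed hydrolysis of the dioxolane and of the phenolic MOM ether, during which the benzylic C–O bond should not ionise because it is still silylated and ring A now carries the carboxyl group and a methoxy group twisted out of conjugation.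

Step 14
Reactants: 26 6-(2-formyl-6-hydroxy-4-methylphenoxy)-2-methoxy-3-[(1S)-3-methyl-1-(triisopropylsilyloxy)butyl]benzoic acid
Product: 27 tenellic acid B, 6-(2-formyl-6-hydroxy-4-methylphenoxy)-3-[(1S)-1-hydroxy-3-methylbutyl]-2-methoxybenzoic acid
Conditions: n-Bu4NF (4 equiv), THF, 0 °C → rt; dilute HCl work-up
Reagents that add atoms: none
Why: Fluoride-induced desilylation cleaves only the Si–O bond, so the (S) configuration is retained and the target is released.

**Compound list**
1 | 4-hydroxy-2-methoxybenzaldehyde | COc1cc(O)ccc1C=O | starting material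
2 | isobutylmagnesium bromide | CC(C)C[Mg]Br | starting material
3 | rac-4-(1-hydroxy-3-methylbutyl)-3-methoxyphenol | COc1cc(O)ccc1C(O)CC(C)C | intermediate
4 | 1-(4-hydroxy-2-methoxyphenyl)-3-methylbutan-1-one | COc1cc(O)ccc1C(=O)CC(C)C | intermediate
5 | 3-methoxy-4-(3-methylbutanoyl)phenyl N-isopropylcarbamate | COc1cc(OC(=O)NC(C)C)ccc1C(=O)CC(C)C | intermediate
6 | 4-[(1S)-1-hydroxy-3-methylbutyl]-3-methoxyphenyl N-isopropylcarbamate | COc1cc(OC(=O)NC(C)C)ccc1[C@@H](O)CC(C)C | intermediate
7 | 3-methoxy-4-[(1S)-3-methyl-1-(triisopropylsilyloxy)butyl]phenyl N-isopropylcarbamate | COc1cc(OC(=O)NC(C)C)ccc1[C@@H](O[Si](C(C)C)(C(C)C)C(C)C)CC(C)C | intermediate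
8 | N-silyl carbamate: 3-methoxy-4-[(1S)-3-methyl-1-(triisopropylsilyloxy)butyl]phenyl N-(tert-butyldimethylsilyl)-N-isopropylcarbamate | COc1cc(OC(=O)N(C(C)C)[Si](C)(C)C(C)(C)C)ccc1[C@@H](O[Si](C(C)C)(C(C)C)C(C)C)CC(C)C | intermediate (not isolated)
9 | aryllithium: 8 lithiated at the ring carbon between OCH3 and the carbamate oxygen | COc1c([Li])c(OC(=O)N(C(C)C)[Si](C)(C)C(C)(C)C)ccc1[C@@H](O[Si](C(C)C)(C(C)C)C(C)C)CC(C)C | intermediate (not isolated)
10 | N-silyl arylsilane: 3-methoxy-4-[(1S)-3-methyl-1-(triisopropylsilyloxy)butyl]-2-(trimethylsilyl)phenyl N-(tert-butyldimethylsilyl)-N-isopropylcarbamate | COc1c([Si](C)(C)C)c(OC(=O)N(C(C)C)[Si](C)(C)C(C)(C)C)ccc1[C@@H](O[Si](C(C)C)(C(C)C)C(C)C)CC(C)C | intermediate (not isolated)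
11 | 3-methoxy-4-[(1S)-3-methyl-1-(triisopropylsilyloxy)butyl]-2-(trimethylsilyl)phenyl N-isopropylcarbamate | COc1c([Si](C)(C)C)c(OC(=O)NC(C)C)ccc1[C@@H](O[Si](C(C)C)(C(C)C)C(C)C)CC(C)C | intermediate
12 | silylphenol: 3-methoxy-4-[(1S)-3-methyl-1-(triisopropylsilyloxy)butyl]-2-(trimethylsilyl)phenol | COc1c([Si](C)(C)C)c(O)ccc1[C@@H](O[Si](C(C)C)(C(C)C)C(C)C)CC(C)C | intermediate (not isolated)
13 | 3-methoxy-4-[(1S)-3-methyl-1-(triisopropylsilyloxy)butyl]-2-(trimethylsilyl)phenyl trifluoromethanesulfonate (ring A aryne precursor) | COc1c([C@@H](O[Si](C(C)C)(C(C)C)C(C)C)CC(C)C)ccc(OS(=O)(=O)C(F)(F)F)c1[Si](C)(C)C | intermediate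
14 | 2-methoxy-4-methylphenol | COc1cc(C)ccc1O | starting material
15 | salicyl alcohol: 2-(hydroxymethyl)-6-methoxy-4-methylphenol (as its magnesium salt) | COc1cc(C)cc(CO)c1O | intermediate (not isolated)
16 | 2-hydroxy-3-methoxy-5-methylbenzaldehyde | COc1cc(C)cc(C=O)c1O | intermediate
17 | 2,3-dihydroxy-5-methylbenzaldehyde | Cc1cc(O)c(O)c(C=O)c1 | intermediate
18 | disodium dianion: disodium 3-formyl-5-methylbenzene-1,2-diolate | Cc1cc([O-])c([O-])c(C=O)c1.[Na+].[Na+] | intermediate (not isolated)
19 | 2-hydroxy-3-(methoxymethoxy)-5-methylbenzaldehyde | COCOc1cc(C)cc(C=O)c1O | intermediate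
20 | 2-(1,3-dioxolan-2-yl)-6-(methoxymethoxy)-4-methylphenol (protected ring B phenol) | COCOc1cc(C)cc(C2OCCO2)c1O | intermediate
21 | carbon dioxide | O=C=O | starting material
22 | potassium phenoxide: potassium 2-(1,3-dioxolan-2-yl)-6-(methoxymethoxy)-4-methylphenoxide | COCOc1cc(C)cc(C2OCCO2)c1[O-].[K+] | intermediate (not isolated)
23 | aryne: 1,2-didehydro-3-methoxy-4-[(1S)-3-methyl-1-(triisopropylsilyloxy)butyl]benzene (triple bond C1–C6 of ring A) | COC1=C([C@@H](O[Si](C(C)C)(C(C)C)C(C)C)CC(C)C)C=CC#C1 | intermediate (not isolated)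
24 | arylpotassium: {6-[2-(1,3-dioxolan-2-yl)-6-(methoxymethoxy)-4-methylphenoxy]-2-methoxy-3-[(1S)-3-methyl-1-(triisopropylsilyloxy)butyl]phenyl}potassium | COc1c([C@@H](O[Si](C(C)C)(C(C)C)C(C)C)CC(C)C)ccc(Oc2c(OCOC)cc(C)cc2C2OCCO2)c1[K] | intermediate (not isolated)
25 | 6-[2-(1,3-dioxolan-2-yl)-6-(methoxymethoxy)-4-methylphenoxy]-2-methoxy-3-[(1S)-3-methyl-1-(triisopropylsilyloxy)butyl]benzoic acid | COc1c([C@@H](O[Si](C(C)C)(C(C)C)C(C)C)CC(C)C)ccc(Oc2c(OCOC)cc(C)cc2C2OCCO2)c1C(=O)O | intermediate
26 | 6-(2-formyl-6-hydroxy-4-methylphenoxy)-2-methoxy-3-[(1S)-3-methyl-1-(triisopropylsilyloxy)butyl]benzoic acid | COc1c([C@@H](O[Si](C(C)C)(C(C)C)C(C)C)CC(C)C)ccc(Oc2c(O)cc(C)cc2C=O)c1C(=O)O | intermediate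
27 | tenellic acid B, 6-(2-formyl-6-hydroxy-4-methylphenoxy)-3-[(1S)-1-hydroxy-3-methylbutyl]-2-methoxybenzoic acid | COc1c([C@@H](O)CC(C)C)ccc(Oc2c(O)cc(C)cc2C=O)c1C(=O)O | target

**Step count**
Total: 14 steps. Longest linear sequence: 10 steps (steps 1–7, 12, 13, 14); the ring B branch (steps 8–11) joins at step 12.

**Steps most likely to fail**

Step 12. The C1 anion may be protonated by adventitious proton donors before it meets carbon dioxide. The phenoxide may also be tied up by carbon dioxide as its carbonate and then attack through the carbonate oxygen with acyl transfer to C1, or the aryl anion may add to a second aryne. Fallback (sets out from 13 and 20, returns at 25): the two bonds are made in two known operations. Fluoride-induced O-arylation of the free phenol 20 with 13 (CsF, MeCN, rt), in which the phenol itself protonates the aryl anion, should give 2-{2-[3-methoxy-4-[(1S)-3-methyl-1-(triisopropylsilyloxy)butyl]phenoxy]-3-(methoxymethoxy)-5-methylphenyl}-1,3-dioxolane F1. Directed ortho-lithiation of the ring A proton flanked by the methoxy and aryloxy oxygens (n-BuLi, TMEDA, THF, −78 → −20 °C) and quenching with carbon dioxide should then give 25.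

Step 6. Lithiation may drift to the other position ortho to the carbamate, because the bulky side chain pushes the methoxy methyl toward the intended site; the benzylic C–H may also be removed with silyl migration. Fallback (sets out from 1, returns at 13): silicon is introduced before the side chain exists. 1 is carbamoylated (i-PrNCO, Et3N) to 4-formyl-3-methoxyphenyl N-isopropylcarbamate F2. The aldehyde is masked (HC(OMe)3, MeOH, PPTS) as 4-(dimethoxymethyl)-3-methoxyphenyl N-isopropylcarbamate F3. The lithiation–silylation conditions of step 6 on this small substrate should give 4-(dimethoxymethyl)-3-methoxy-2-(trimethylsilyl)phenyl N-isopropylcarbamate F4. Mild aqueous acid (PPTS, acetone/H2O) frees 4-formyl-3-methoxy-2-(trimethylsilyl)phenyl N-isopropylcarbamate F5. The conditions of step 7 give 4-formyl-3-methoxy-2-(trimethylsilyl)phenyl trifluoromethanesulfonate F6. Addition of 2 at −78 °C gives racemic 4-(1-hydroxy-3-methylbutyl)-3-methoxy-2-(trimethylsilyl)phenyl trifluoromethanesulfonate F7. Dess–Martin oxidation gives 3-methoxy-4-(3-methylbutanoyl)-2-(trimethylsilyl)phenyl trifluoromethanesulfonate F8. The reduction of step 4 gives 4-[(1S)-1-hydroxy-3-methylbutyl]-3-methoxy-2-(trimethylsilyl)phenyl trifluoromethanesulfonate F9, and TIPSOTf/2,6-lutidine gives 13.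

Step 11. The MOM group may be lost by acetal exchange with the diol under the acid catalyst, or the ortho-hydroxy acetal may revert to the aldehyde during isolation. Fallback (sets out from 19, returns at 20): the phenol is masked so that acetalisation can be run under aprotic low-temperature conditions. Acetylation (Ac2O, pyridine) gives 2-formyl-6-(methoxymethoxy)-4-methylphenyl acetate F10. Acetalisation with 1,2-bis(trimethylsilyloxy)ethane and catalytic TMSOTf (CH2Cl2, −78 °C) gives 2-(1,3-dioxolan-2-yl)-6-(methoxymethoxy)-4-methylphenyl acetate F11. Methanolysis (K2CO3, MeOH, rt) returns 20.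

**Further compounds**
F1 | step 12 | 2-{2-[3-methoxy-4-[(1S)-3-methyl-1-(triisopropylsilyloxy)butyl]phenoxy]-3-(methoxymethoxy)-5-methylphenyl}-1,3-dioxolane | COc1c([C@@H](O[Si](C(C)C)(C(C)C)C(C)C)CC(C)C)ccc(Oc2c(OCOC)cc(C)cc2C2OCCO2)c1
F2 | step 6 | 4-formyl-3-methoxyphenyl N-isopropylcarbamate | COc1cc(OC(=O)NC(C)C)ccc1C=O
F3 | step 6 | 4-(dimethoxymethyl)-3-methoxyphenyl N-isopropylcarbamate | COc1cc(OC(=O)NC(C)C)ccc1C(OC)OC
F4 | step 6 | 4-(dimethoxymethyl)-3-methoxy-2-(trimethylsilyl)phenyl N-isopropylcarbamate | COc1c([Si](C)(C)C)c(OC(=O)NC(C)C)ccc1C(OC)OC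
F5 | step 6 | 4-formyl-3-methoxy-2-(trimethylsilyl)phenyl N-isopropylcarbamate | COc1c([Si](C)(C)C)c(OC(=O)NC(C)C)ccc1C=O
F6 | step 6 | 4-formyl-3-methoxy-2-(trimethylsilyl)phenyl trifluoromethanesulfonate | COc1c([Si](C)(C)C)c(OS(=O)(=O)C(F)(F)F)ccc1C=O
F7 | step 6 | rac-4-(1-hydroxy-3-methylbutyl)-3-methoxy-2-(trimethylsilyl)phenyl trifluoromethanesulfonate | COc1c([Si](C)(C)C)c(OS(=O)(=O)C(F)(F)F)ccc1C(O)CC(C)C
F8 | step 6 | 3-methoxy-4-(3-methylbutanoyl)-2-(trimethylsilyl)phenyl trifluoromethanesulfonate | COc1c([Si](C)(C)C)c(OS(=O)(=O)C(F)(F)F)ccc1C(=O)CC(C)C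
F9 | step 6 | 4-[(1S)-1-hydroxy-3-methylbutyl]-3-methoxy-2-(trimethylsilyl)phenyl trifluoromethanesulfonate | COc1c([Si](C)(C)C)c(OS(=O)(=O)C(F)(F)F)ccc1[C@@H](O)CC(C)C
F10 | step 11 | 2-formyl-6-(methoxymethoxy)-4-methylphenyl acetate | COCOc1cc(C)cc(C=O)c1OC(C)=O
F11 | step 11 | 2-(1,3-dioxolan-2-yl)-6-(methoxymethoxy)-4-methylphenyl acetate | COCOc1cc(C)cc(C2OCCO2)c1OC(C)=O
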